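**Plan**

- Retrosynthesis: the C9–C10 bond of the side-chain diene is cut first (Suzuki–Miyaura), leaving an iodoalkene at C9. Next the ring bonds C3–O and C6–O are cut together (singlet-oxygen [4+2]) once C4–C5 is written as an alkene. Last, the acyclic triene is cut at C4–C5 (Negishi coupling).
- Enabling feature (ester carbon = C1): ring carbons C3–C6 of the 1,2-dioxane are a 1,3-diene in disguise, with both ring oxygens 1,4 across it. The quaternary C6, whose CH3 and C7 methylene are too alike for steric relay, is encoded as the geometry of the trisubstituted C5=C6 alkene.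
- Forward: propargyl alcohol gives the C2-symmetric C5–C9 bis(iodoalkene) 7 by two methylaluminations, and pent-3-yn-1-ol gives the C1–C4 alkenylzinc. Mono-coupling and oxidation at C1 give triene ester 16, and the cycloaddition closes the only ring (17). Resolution, diimide reduction, C3 equilibration and coupling with the boronate from 1-phenylbut-2-yne follow.
- Stereochemistry: all alkene geometries come from syn carbo- or hydrometalation. The C3/C6 relative configuration comes from the 3E,5E geometry (suprafacial addition), and the absolute configuration from resolution of 17. C4 is set by diimide anti to both arms, and C3 is finally inverted to the equatorial, thermodynamic configuration.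

Key step: step 10

Assumption: chain numbering is used throughout (ester carbon C1, ring carbons C3–C6, iodoalkene carbon C9). Racemic 17 is drawn as the enantiomer carried forward, and the HPLC fraction with this configuration is to be identified by chiroptical correlation with the final product.

**Route**

Step 1
Reactants: 1 prop-2-yn-1-ol
Product: 3 (E)-3-iodo-2-methylprop-2-en-1-ol, via alkenylalane 2 (not isolated)
Conditions: AlMe3 (3 equiv), Cp2ZrCl2 (25 mol %), CH2Cl2, 0 °C to rt; then I2, THF, −30 to 0 °C; aq K2CO3
Reagents that add atoms: trimethylaluminium, C[Al](C)C; iodine, II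
Why: Zirconium-catalysed methylalumination (Negishi carboalumination) adds CH3 and Al syn across the alkyne with Al on the terminal carbon, the hydroxyl being carried as its aluminium alkoxide, and iodinolysis with retention should give the E-iodoalkene.

Step 2
Reactants: 3 (E)-3-iodo-2-methylprop-2-en-1-ol
Product: 4 (E)-3-bromo-1-iodo-2-methylprop-1-ene
Conditions: CBr4, PPh3, CH2Cl2, 0 °C
Reagents that add atoms: tetrabromomethane, BrC(Br)(Br)Br
Why: The Appel reaction converts the primary allylic alcohol into the bromide under neutral conditions that leave the iodoalkene and its geometry untouched.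

Step 3
Reactants: 4 (E)-3-bromo-1-iodo-2-methylprop-1-ene
Product: 5 (E)-1-iodo-2-methylpent-1-en-4-yne
Conditions: HC≡CMgBr (2.5 equiv), CuBr·SMe2 (10 mol %), THF, 0 °C to rt
Reagents that add atoms: ethynylmagnesium bromide, C#C[Mg]Br
Why: Copper-catalysed allylic substitution by an alkynyl Grignard reagent should take place at the unhindered CH2 terminus (SN2, the SN2' terminus bearing iodine) to give the skipped enyne, the iodoalkene being inert to the acetylide at room temperature.

Step 4
Reactants: 5 (E)-1-iodo-2-methylpent-1-en-4-yne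
Product: 7 (1E,4E)-1,5-diiodo-2,4-dimethylpenta-1,4-diene, via alkenylalane 6 (not isolated)
Conditions: AlMe3 (2 equiv), Cp2ZrCl2 (20 mol %), CH2Cl2, 0 °C to rt; then I2, THF, −30 to 0 °C; aq K2CO3
Reagents that add atoms: trimethylaluminium, C[Al](C)C; iodine, II
Why: A second Negishi methylalumination–iodination of the terminal alkyne sets the other E-2-methyl-1-iodoalkene; the product is C2-symmetric, so either iodide can later serve as C5 and the other remains as C9.

Step 5
Reactants: 8 pent-3-yn-1-ol
Product: 9 tert-butyldimethyl(pent-3-yn-1-yloxy)silane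
Conditions: TBSCl, imidazole, CH2Cl2, rt
Reagents that add atoms: tert-butyldimethylsilyl chloride, CC(C)(C)[Si](C)(C)Cl
Why: Standard silylation masks the hydroxyl so that it does not consume the zirconium hydride in the next step.

Step 6
Reactants: 9 tert-butyldimethyl(pent-3-yn-1-yloxy)silane; 7 (1E,4E)-1,5-diiodo-2,4-dimethylpenta-1,4-diene
Product: 12 tert-butyl{[(3E,5E,8E)-9-iodo-4,6,8-trimethylnona-3,5,8-trien-1-yl]oxy}dimethylsilane, via alkenylzirconocene 10 (not isolated), via alkenylzinc chloride 11 (not isolated)
Conditions: Cp2Zr(H)Cl (1.5 equiv), THF, 50 °C; then ZnCl2 (1.6 equiv), 0 °C; then 7 (3 equiv), Pd(PPh3)4 (5 mol %), THF, 0 °C to rt; excess 7 recovered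
Reagents that add atoms: none
Why: Schwartz hydrozirconation adds H and Zr syn, and equilibration with excess hydride should move Zr to the less hindered methyl-bearing C4; transmetalation to zinc then allows a Negishi coupling with retention at both partners, forming C4–C5 with 3E,5E geometry, while the excess of symmetric 7 keeps the reaction at mono-coupling.

Step 7
Reactants: 12 tert-butyl{[(3E,5E,8E)-9-iodo-4,6,8-trimethylnona-3,5,8-trien-1-yl]oxy}dimethylsilane
Product: 13 (3E,5E,8E)-9-iodo-4,6,8-trimethylnona-3,5,8-trien-1-ol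
Conditions: Bu4NF, THF, 0 °C; aq NH4Cl
Reagents that add atoms: none
Why: Fluoride-mediated desilylation frees the primary alcohol without affecting the diene or the iodoalkene.

Step 8
Reactants: 13 (3E,5E,8E)-9-iodo-4,6,8-trimethylnona-3,5,8-trien-1-ol
Product: 15 (3E,5E,8E)-9-iodo-4,6,8-trimethylnona-3,5,8-trienoic acid, via aldehyde 14 (not isolated)
Conditions: TEMPO (20 mol %), PhI(OAc)2 (2.2 equiv), MeCN/H2O 1:1, rt, dark
Reagents that add atoms: water, O
Why: The oxoammonium-mediated oxidation (TEMPO/PhI(OAc)2) takes the alcohol through the aldehyde hydrate to the acid in one pot without base, so the C3=C4 bond should not migrate into conjugation with the carbonyl.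

Step 9
Reactants: 15 (3E,5E,8E)-9-iodo-4,6,8-trimethylnona-3,5,8-trienoic acid
Product: 16 methyl (3E,5E,8E)-9-iodo-4,6,8-trimethylnona-3,5,8-trienoate
Conditions: Me3SiCHN2, PhMe/MeOH 4:1, 0 °C
Reagents that add atoms: trimethylsilyldiazomethane, C[Si](C)(C)C=[N+]=[N-]
Why: Esterification with trimethylsilyldiazomethane is base-free and therefore keeps the β,γ-unsaturated dienoate deconjugated.

Step 10
Reactants: 16 methyl (3E,5E,8E)-9-iodo-4,6,8-trimethylnona-3,5,8-trienoate
Product: 17 methyl 2-[(3R,6S)-6-[(E)-3-iodo-2-methylprop-2-en-1-yl]-4,6-dimethyl-3,6-dihydro-1,2-dioxin-3-yl]acetate (racemate; this enantiomer drawn)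
Conditions: O2, tetraphenylporphyrin (1 mol %), CH2Cl2, −20 °C, visible light (λ > 400 nm); base-free work-up
Reagents that add atoms: dioxygen, O=O
Why: Triplet-excited tetraphenylporphyrin transfers energy to O2, and the resulting singlet oxygen adds as the 2π partner across C3 and C6 of the cisoid 3E,5E-diene in a concerted suprafacial [4+2] cycloaddition (hetero-Diels–Alder reaction), the closest known reaction type being the photooxygenation of acyclic 1,3-dienes with a disubstituted terminus to 3,6-dihydro-1,2-dioxines. The six-membered 1,2-dioxine ring closes by this cycloaddition, both C–O bonds forming on one face of the diene. C3 and C6 are set relative to each other by the alkene geometries: the two outward groups (the C2 arm on C3 and the C7 arm on C6) must end cis, with the inward H and CH3 on the other face, and since neither diene face is preferred 17 is racemic. The step needs [4+2] to win over the ene reaction and over attack at C8=C9: the C4 methyl clashes with the inward C6 methyl in the s-trans rotamer and so raises the population of the cisoid form, which has only H and CH3 inside. The iodoalkene is electron-poor and should be left alone, and the ester lowers the reactivity of the C2 hydrogens toward ene abstraction. A non-polar solvent, low temperature and long-wavelength light are chosen to disfavour perepoxide or zwitterion pathways and photolysis of the C–I bond.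

Step 11
Reactants: 17 methyl 2-[(3R,6S)-6-[(E)-3-iodo-2-methylprop-2-en-1-yl]-4,6-dimethyl-3,6-dihydro-1,2-dioxin-3-yl]acetate (racemate)
Product: 18 methyl 2-[(3R,6S)-6-[(E)-3-iodo-2-methylprop-2-en-1-yl]-4,6-dimethyl-3,6-dihydro-1,2-dioxin-3-yl]acetate (single enantiomer)
Conditions: preparative HPLC, amylose tris(3,5-dimethylphenylcarbamate) stationary phase, hexane/2-propanol, rt
Reagents that add atoms: none
Why: Chromatographic resolution on a polysaccharide chiral stationary phase separates the enantiomers without any reagent, which matters because the allylic C3–H of the dihydrodioxine is prone to base-induced Kornblum–DeLaMare cleavage; no stereocenter is formed, and the 3R,6S fraction is identified by chiroptical correlation with the final product.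

Step 12
Reactants: 18 methyl 2-[(3R,6S)-6-[(E)-3-iodo-2-methylprop-2-en-1-yl]-4,6-dimethyl-3,6-dihydro-1,2-dioxin-3-yl]acetate
Product: 19 methyl 2-[(3R,4R,6R)-6-[(E)-3-iodo-2-methylprop-2-en-1-yl]-4,6-dimethyl-1,2-dioxan-3-yl]acetate
Conditions: KO2CN=NCO2K (excess, in portions), AcOH, MeOH/CH2Cl2, 0 °C to rt, dark
Reagents that add atoms: none
Why: Diimide reduction, the standard way to saturate 3,6-dihydro-1,2-dioxines without breaking O–O, delivers two hydrogens syn to the face of C4=C5 opposite the two cis carbon arms (in the half-chair with the C6 arm pseudoaxial the lower face carries only the pseudoaxial C3–H), so the C4 methyl should end cis to both arms (4R; the C6 descriptor changes from S to R only because C5 loses priority), while the trisubstituted iodoalkene should react much more slowly.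

Step 13
Reactants: 19 methyl 2-[(3R,4R,6R)-6-[(E)-3-iodo-2-methylprop-2-en-1-yl]-4,6-dimethyl-1,2-dioxan-3-yl]acetate
Product: 21 methyl 2-[(3S,4R,6R)-6-[(E)-3-iodo-2-methylprop-2-en-1-yl]-4,6-dimethyl-1,2-dioxan-3-yl]acetate, via hydroperoxy enoate 20 (not isolated)
Conditions: Cs2CO3 (0.5 equiv), MeOH, 0 °C to rt; AcOH quench; chromatography, recovered 19 resubmitted
Reagents that add atoms: none
Why: Methoxide reversibly opens the ring by E1cB loss of the C6 peroxide anion from the ester enolate, and 20 recloses by 6-exo hydroperoxide conjugate addition (retro-oxa-Michael/oxa-Michael equilibration, the reverse and forward of the base-mediated hydroperoxide Michael cyclisations that build 1,2-dioxane-3-acetates), so C3 should settle with the acetate arm equatorial and trans to the equatorial C4 methyl (3S), C4 and C6 not being involved.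

Step 14
Reactants: 22 1-phenylbut-2-yne
Product: 24 [(E)-3-iodobut-2-en-1-yl]benzene, via alkenylzirconocene 23 (not isolated)
Conditions: Cp2Zr(H)Cl (1.5 equiv), THF, 50 °C; then I2, THF, 0 °C
Reagents that add atoms: iodine, II
Why: Schwartz hydrozirconation under equilibrating conditions should place Zr on the methyl-bearing carbon cis to the new hydrogen, and iodinolysis with retention then gives the E-iodoalkene with CH3 cis to the benzyl group.

Step 15
Reactants: 24 [(E)-3-iodobut-2-en-1-yl]benzene
Product: 26 4,4,5,5-tetramethyl-2-[(Z)-4-phenylbut-2-en-2-yl]-1,3,2-dioxaborolane, via alkenyllithium 25 (not isolated)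
Conditions: t-BuLi (2.1 equiv), Et2O, −78 °C; then 2-isopropoxy-4,4,5,5-tetramethyl-1,3,2-dioxaborolane, −78 °C to rt
Reagents that add atoms: 2-isopropoxy-4,4,5,5-tetramethyl-1,3,2-dioxaborolane, CC(C)OB1OC(C)(C)C(C)(C)O1
Why: Iodine–lithium exchange and borylation both proceed with retention, so boron stays trans to the benzyl group (the descriptor reads Z only because boron ranks below carbon), and chromatography of the boronate removes any minor regioisomer carried from step 14.

Step 16
Reactants: 21 methyl 2-[(3S,4R,6R)-6-[(E)-3-iodo-2-methylprop-2-en-1-yl]-4,6-dimethyl-1,2-dioxan-3-yl]acetate; 26 4,4,5,5-tetramethyl-2-[(Z)-4-phenylbut-2-en-2-yl]-1,3,2-dioxaborolane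
Product: 27 methyl 2-[(3S,4R,6R)-6-[(2E,4E)-2,4-dimethyl-6-phenylhexa-2,4-dien-1-yl]-4,6-dimethyl-1,2-dioxan-3-yl]acetate
Conditions: PdCl2(dppf) (10 mol %), AsPh3 (20 mol %), Cs2CO3 (2 equiv), DMF/THF/H2O, rt, degassed, dark
Reagents that add atoms: none
Why: The Suzuki–Miyaura coupling joins C9 to C10 with retention of both alkene geometries to give the 8E,10E diene; the saturated dialkyl peroxide is expected to tolerate zerovalent palladium at room temperature as in cross-couplings of related peroxide-bearing iodoalkenes, and the mild carbonate base cannot erode C3 because its equatorial configuration is already the thermodynamic one.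

**Compound list**

1 | prop-2-yn-1-ol | C#CCO | starting material
2 | dimethylaluminium (E)-3-(dimethylalumanyl)-2-methylprop-2-en-1-olate | C[Al](C)OC/C(C)=C/[Al](C)C | intermediate (not isolated)
3 | (E)-3-iodo-2-methylprop-2-en-1-ol | OC/C(C)=C/I | intermediate
4 | (E)-3-bromo-1-iodo-2-methylprop-1-ene | BrC/C(C)=C/I | intermediate
5 | (E)-1-iodo-2-methylpent-1-en-4-yne | C#CC/C(C)=C/I | intermediate
6 | [(1E,4E)-5-iodo-2,4-dimethylpenta-1,4-dien-1-yl]dimethylalumane | C[Al](C)/C=C(C)/C/C(C)=C/I | intermediate (not isolated)
7 | (1E,4E)-1,5-diiodo-2,4-dimethylpenta-1,4-diene | I/C=C(C)/C/C(C)=C/I | intermediate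
8 | pent-3-yn-1-ol | CC#CCCO | starting material
9 | tert-butyldimethyl(pent-3-yn-1-yloxy)silane | CC#CCCO[Si](C)(C)C(C)(C)C | intermediate
10 | chlorobis(cyclopentadienyl)[(E)-5-(tert-butyldimethylsilyloxy)pent-2-en-2-yl]zirconium (cyclopentadienyl rings drawn σ-bonded) | C/C(=C\CCO[Si](C)(C)C(C)(C)C)[Zr](Cl)(C1C=CC=C1)C1C=CC=C1 | intermediate (not isolated)
11 | [(E)-5-(tert-butyldimethylsilyloxy)pent-2-en-2-yl]zinc chloride | C/C(=C\CCO[Si](C)(C)C(C)(C)C)[Zn]Cl | intermediate (not isolated)
12 | tert-butyl{[(3E,5E,8E)-9-iodo-4,6,8-trimethylnona-3,5,8-trien-1-yl]oxy}dimethylsilane | CC(C)(C)[Si](C)(C)OCC/C=C(C)/C=C(C)/C/C(C)=C/I | intermediate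
13 | (3E,5E,8E)-9-iodo-4,6,8-trimethylnona-3,5,8-trien-1-ol | OCC/C=C(C)/C=C(C)/C/C(C)=C/I | intermediate
14 | (3E,5E,8E)-9-iodo-4,6,8-trimethylnona-3,5,8-trienal | O=CC/C=C(C)/C=C(C)/C/C(C)=C/I | intermediate (not isolated)
15 | (3E,5E,8E)-9-iodo-4,6,8-trimethylnona-3,5,8-trienoic acid | OC(=O)C/C=C(C)/C=C(C)/C/C(C)=C/I | intermediate
16 | methyl (3E,5E,8E)-9-iodo-4,6,8-trimethylnona-3,5,8-trienoate | COC(=O)C/C=C(C)/C=C(C)/C/C(C)=C/I | intermediate
17 | methyl 2-[(3R,6S)-6-[(E)-3-iodo-2-methylprop-2-en-1-yl]-4,6-dimethyl-3,6-dihydro-1,2-dioxin-3-yl]acetate, racemate (C2 arm and C7 arm cis; one enantiomer drawn) | COC(=O)C[C@H]1OO[C@@](C)(C/C(C)=C/I)C=C1C | intermediate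
18 | methyl 2-[(3R,6S)-6-[(E)-3-iodo-2-methylprop-2-en-1-yl]-4,6-dimethyl-3,6-dihydro-1,2-dioxin-3-yl]acetate, single enantiomer | COC(=O)C[C@H]1OO[C@@](C)(C/C(C)=C/I)C=C1C | intermediate
19 | methyl 2-[(3R,4R,6R)-6-[(E)-3-iodo-2-methylprop-2-en-1-yl]-4,6-dimethyl-1,2-dioxan-3-yl]acetate | COC(=O)C[C@H]1OO[C@@](C)(C/C(C)=C/I)C[C@H]1C | intermediate
20 | methyl (2E,4R,6R,8E)-6-hydroperoxy-9-iodo-4,6,8-trimethylnona-2,8-dienoate | COC(=O)/C=C/[C@H](C)C[C@@](C)(OO)C/C(C)=C/I | intermediate (not isolated)
21 | methyl 2-[(3S,4R,6R)-6-[(E)-3-iodo-2-methylprop-2-en-1-yl]-4,6-dimethyl-1,2-dioxan-3-yl]acetate | COC(=O)C[C@@H]1OO[C@@](C)(C/C(C)=C/I)C[C@H]1C | intermediate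
22 | 1-phenylbut-2-yne | CC#CCc1ccccc1 | starting material
23 | chlorobis(cyclopentadienyl)[(E)-4-phenylbut-2-en-2-yl]zirconium (cyclopentadienyl rings drawn σ-bonded) | C/C(=C\Cc1ccccc1)[Zr](Cl)(C1C=CC=C1)C1C=CC=C1 | intermediate (not isolated)
24 | [(E)-3-iodobut-2-en-1-yl]benzene | C/C(I)=C\Cc1ccccc1 | intermediate
25 | [(Z)-4-phenylbut-2-en-2-yl]lithium (Li trans to the benzyl group) | [Li]/C(C)=C/Cc1ccccc1 | intermediate (not isolated)
26 | 4,4,5,5-tetramethyl-2-[(Z)-4-phenylbut-2-en-2-yl]-1,3,2-dioxaborolane (B trans to the benzyl group) | C/C(B1OC(C)(C)C(C)(C)O1)=C\Cc1ccccc1 | intermediate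
27 | methyl 2-[(3S,4R,6R)-6-[(2E,4E)-2,4-dimethyl-6-phenylhexa-2,4-dien-1-yl]-4,6-dimethyl-1,2-dioxan-3-yl]acetate | COC(=O)C[C@@H]1OO[C@@](C)(C/C(C)=C/C(C)=C/Cc2ccccc2)C[C@H]1C | target

**Step count and risks**

Total steps: 16. Longest linear sequence: 13 steps (1 → 3 → 4 → 5 → 7 → 12 → 13 → 15 → 16 → 17 → 18 → 19 → 21 → 27, i.e. steps 1–4, 6–13 and 16).

The three steps most likely to fail:

Step 13 (inversion of C3). The ester enolate that mediates ring opening may instead attack the O–O bond, closing an epoxide with loss of the peroxide. Kinetic reclosure may also return mainly 19, so that equilibrium is reached only at the cost of material. The fallback changes the oxidation level so that no ester enolate is needed. It sets out from 19: i-Bu2AlH (CH2Cl2, −78 °C) would give the cis-configured dioxanyl acetaldehyde F1. Under weakly acidic buffering (pyridinium p-toluenesulfonate, CH2Cl2, rt) the β-peroxy aldehyde should equilibrate through its enol and the ring-opened hydroperoxy enal F2 (not isolated) to the equatorial, trans-configured aldehyde F3. Oxidation with NaClO2/NaH2PO4/2-methylbut-2-ene would give the trans-configured dioxanyl acetic acid F4, and Me3SiCHN2 returns the route at 21.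

Step 10 (key cycloaddition). Ene hydroperoxidation at the allylic positions (C2–H, C4–CH3, C6–CH3) or stepwise perepoxide pathways may outrun the concerted [4+2] if the cisoid diene is too sparsely populated. The fallback keeps the same two C–O bonds and the same ring closure but forms them through the diene radical cation and ground-state oxygen, a manifold with no ene channel and no need for a planar cisoid diene. It sets out from 16: (4-BrC6H4)3N(SbCl6) (5 mol %), O2, CH2Cl2, −78 °C, the aminium-salt-catalysed cation-radical oxygenation of 1,3-dienes to 1,2-dioxines. It returns to the route at 17 (F0, no new compound). Because this addition is stepwise, the cis relationship of the two arms would have to be confirmed before step 12.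

Step 12 (diimide reduction). Facial discrimination in hydrogen delivery to C4=C5 may be insufficient. The hindered trisubstituted ring alkene may also react so slowly that the large excess of diimide begins to reduce the iodoalkene. The fallback moves cycloaddition and reduction to the silyl ether series and oxidises C1 afterwards. There the C3 arm is a bulkier 2-silyloxyethyl group that should shield its face better, and no base- or acid-sensitive carbonyl limits reagent excess and reaction time. It sets out from 12: photooxygenation as in step 10 would give the racemic silyloxyethyl dihydrodioxine F5. Resolution as in step 11 would give its 3R,6S enantiomer F6, and diimide as in step 12 the silyloxyethyl dioxane F7. Bu4NF would free the dioxanyl ethanol F8, and TEMPO/PhI(OAc)2 (passing through aldehyde F1) would give the cis-configured dioxanyl acetic acid F9. Me3SiCHN2 returns the route at 19. This order also avoids the isomerisation-prone dienyl acid 15.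

Further compounds
F1 | step 13 | 2-[(3R,4R,6R)-6-[(E)-3-iodo-2-methylprop-2-en-1-yl]-4,6-dimethyl-1,2-dioxan-3-yl]acetaldehyde | O=CC[C@H]1OO[C@@](C)(C/C(C)=C/I)C[C@H]1C
F2 | step 13 | (2E,4R,6R,8E)-6-hydroperoxy-9-iodo-4,6,8-trimethylnona-2,8-dienal | O=C/C=C/[C@H](C)C[C@@](C)(OO)C/C(C)=C/I
F3 | step 13 | 2-[(3S,4R,6R)-6-[(E)-3-iodo-2-methylprop-2-en-1-yl]-4,6-dimethyl-1,2-dioxan-3-yl]acetaldehyde | O=CC[C@@H]1OO[C@@](C)(C/C(C)=C/I)C[C@H]1C
F4 | step 13 | 2-[(3S,4R,6R)-6-[(E)-3-iodo-2-methylprop-2-en-1-yl]-4,6-dimethyl-1,2-dioxan-3-yl]acetic acid | OC(=O)C[C@@H]1OO[C@@](C)(C/C(C)=C/I)C[C@H]1C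
F0 | step 10 | none | none
F5 | step 12 | tert-butyl{2-[(3R,6S)-6-[(E)-3-iodo-2-methylprop-2-en-1-yl]-4,6-dimethyl-3,6-dihydro-1,2-dioxin-3-yl]ethoxy}dimethylsilane, racemate (one enantiomer drawn) | CC(C)(C)[Si](C)(C)OCC[C@H]1OO[C@@](C)(C/C(C)=C/I)C=C1C
F6 | step 12 | tert-butyl{2-[(3R,6S)-6-[(E)-3-iodo-2-methylprop-2-en-1-yl]-4,6-dimethyl-3,6-dihydro-1,2-dioxin-3-yl]ethoxy}dimethylsilane, single enantiomer | CC(C)(C)[Si](C)(C)OCC[C@H]1OO[C@@](C)(C/C(C)=C/I)C=C1C
F7 | step 12 | tert-butyl{2-[(3R,4R,6R)-6-[(E)-3-iodo-2-methylprop-2-en-1-yl]-4,6-dimethyl-1,2-dioxan-3-yl]ethoxy}dimethylsilane | CC(C)(C)[Si](C)(C)OCC[C@H]1OO[C@@](C)(C/C(C)=C/I)C[C@H]1C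
F8 | step 12 | 2-[(3R,4R,6R)-6-[(E)-3-iodo-2-methylprop-2-en-1-yl]-4,6-dimethyl-1,2-dioxan-3-yl]ethan-1-ol | OCC[C@H]1OO[C@@](C)(C/C(C)=C/I)C[C@H]1C
F9 | step 12 | 2-[(3R,4R,6R)-6-[(E)-3-iodo-2-methylprop-2-en-1-yl]-4,6-dimethyl-1,2-dioxan-3-yl]acetic acid | OC(=O)C[C@H]1OO[C@@](C)(C/C(C)=C/I)C[C@H]1C
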